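**Assumption:** (S)-2-methylglycidol, but-2-yn-1-ol, methyl 2-(hydroxymethyl)acrylate and tiglic acid are purchased; Grignard reagents are treated as reagents. Germacranolide numbering (C1–C15) is used for the target.

## Retrosynthetic overview

1. The C8 tiglate comes from Mitsunobu inversion of the 8-epi alcohol 24. Alcohol 24 comes from an intramolecular Cr-mediated allylation (C7–C8) of bromo-aldehyde 23, which closes the 10-membered carbocycle and creates the α-methylene trans-lactone.
2. The 3(2H)-furanone comes from Au-catalysed 5-endo cyclisation of α′-hydroxy ynone 19. The ynone comes from Sonogashira union (C3–C4) of alkyne diol 7 (C1–C3, C8–C10, C14) with Z-iodoalkenyl butenolide 17 (C4–C7, C11–C13, C15).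
3. Fragment 7 comes from (S)-2-methylglycidol (sets C10) by vinyl opening, ozonolysis/acetalisation and ethynylation.
4. Fragment 17 comes from but-2-yn-1-ol (Z-iodoalkene), vinyl addition and lipase resolution (sets C6), esterification with acrylic acid 10, and ring-closing metathesis.
5. Ring order: butenolide (RCM), then furanone (Au), then 10-membered ring plus methylene lactone (Cr allylation).

## Fragment A (alkyne diol 7)

**Step 1**
Reactants: 1, (S)-2-methylglycidol
Product: 2, (R)-2-methylpent-4-ene-1,2-diol
Conditions: vinylMgBr (3 equiv), CuI (10 mol %), THF, −30 → 0 °C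
Reagents that add atoms: vinylmagnesium bromide, C=C[Mg]Br
Why: Cu-catalysed Grignard epoxide opening (SN2 at the unsubstituted CH2); the quaternary carbinol is untouched and becomes C10 (R).

**Step 2**
Reactants: 2
Product: 3, (R)-1-(tert-butyldiphenylsilyloxy)-2-methylpent-4-en-2-ol
Conditions: TBDPSCl, imidazole, DMF, 0 °C → rt
Reagents that add atoms: TBDPSCl, CC(C)(C)[Si](Cl)(c1ccccc1)c1ccccc1
Why: Selective silylation of the primary over the tertiary hydroxyl, so no γ-OH is free when the aldehyde is unveiled.

**Step 3**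
Reactants: 3
Product: 4, (R)-1-(tert-butyldiphenylsilyloxy)-4,4-dimethoxy-2-methylbutan-2-ol
Conditions: O3, CH2Cl2/MeOH, −78 °C; Me2S; then HC(OMe)3, PPTS, MeOH, rt
Reagents that add atoms: methanol, CO / trimethyl orthoformate, COC(OC)OC
Why: Ozonolysis with reductive work-up, then acid-catalysed acetalisation; the tertiary β-OH cannot form a cyclic acetal, so the open dimethyl acetal (masked C8 aldehyde) results.

**Step 4**
Reactants: 4
Product: 5, (R)-4,4-dimethoxy-2-methylbutane-1,2-diol
Conditions: TBAF, THF, 0 °C → rt
Reagents that add atoms: none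
Why: Fluoride desilylation under non-acidic conditions leaves the acetal intact.

**Step 5**
Reactants: 5
Product: 6, (R)-2-hydroxy-4,4-dimethoxy-2-methylbutanal (used crude)
Conditions: SO3·pyridine, DMSO, iPr2NEt, CH2Cl2, −10 °C
Reagents that add atoms: none
Why: Parikh–Doering oxidation of the primary alcohol only; the α-carbon is quaternary, so it cannot epimerise.

**Step 6**
Reactants: 6
Product: 7, (3RS,4R)-6,6-dimethoxy-4-methylhex-1-yne-3,4-diol
Conditions: HC≡CMgBr (3.5 equiv), THF, −78 → 0 °C
Reagents that add atoms: ethynylmagnesium bromide, C#C[Mg]Br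
Why: Grignard 1,2-addition; the new carbinol (C1) is a mixture, which is irrelevant because it is oxidised in step 16.

## Acrylic acid side branch

**Step 7**
Reactants: 8, methyl 2-(hydroxymethyl)acrylate
Product: 9, methyl 2-[(tert-butyldimethylsilyloxy)methyl]acrylate
Conditions: TBSCl, imidazole, CH2Cl2, 0 °C → rt
Reagents that add atoms: TBSCl, CC(C)(C)[Si](C)(C)Cl
Why: Standard silylation; the OTBS group is Sonogashira-stable and later becomes the allylic bromide.

**Step 8**
Reactants: 9
Product: 10, 2-[(tert-butyldimethylsilyloxy)methyl]acrylic acid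
Conditions: LiOH·H2O, THF/H2O, 0 °C → rt; citric acid to pH 4
Reagents that add atoms: lithium hydroxide/water, O
Why: Saponification of the methyl ester; the primary TBS ether survives mild hydroxide.

## Fragment B (iodoalkenyl butenolide 17)

**Step 9**
Reactants: 11, but-2-yn-1-ol
Product: 12, (Z)-3-iodobut-2-en-1-ol
Conditions: Red-Al, THF, 0 °C → rt; then I2, −78 → 0 °C
Reagents that add atoms: iodine, II
Why: Alkoxide-directed trans-hydroalumination, then iodinolysis with retention, puts I cis to CH2OH; this fixes the 4Z geometry.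

**Step 10**
Reactants: 12
Product: 13, (Z)-3-iodobut-2-enal (used at once, dark)
Conditions: MnO2, CH2Cl2, rt
Reagents that add atoms: none
Why: Mild allylic oxidation that does not isomerise the Z-iodoenal if handled cold and quickly.

**Step 11**
Reactants: 13
Product: 14, rac-(Z)-5-iodohexa-1,4-dien-3-ol
Conditions: vinylMgBr, THF, −78 °C
Reagents that add atoms: vinylmagnesium bromide, C=C[Mg]Br
Why: Grignard 1,2-addition to the enal; I/Mg exchange is negligible at −78 °C.

**Step 12**
Reactants: 14
Product: 15, (S,Z)-5-iodohexa-1,4-dien-3-ol (recovered alcohol, ≤50 %)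
Conditions: Novozym 435 (CAL-B), vinyl acetate, hexane, rt, to ~52 % conversion
Reagents that add atoms: none (only the discarded R enantiomer is acetylated)
Why: Lipase kinetic resolution (Kazlauskas rule: vinyl = medium, iodopropenyl = large, so the R alcohol is acylated); the remaining S alcohol is the C6 stereocentre.

**Step 13**
Reactants: 15 and 10
Product: 16, (S,Z)-5-iodohexa-1,4-dien-3-yl 2-[(tert-butyldimethylsilyloxy)methyl]acrylate
Conditions: DCC, DMAP (cat.), CH2Cl2, 0 °C → rt
Reagents that add atoms: none
Why: Steglich esterification; the C–O bond at the stereocentre is not broken.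

**Step 14**
Reactants: 16
Product: 17, (5S)-3-[(tert-butyldimethylsilyloxy)methyl]-5-[(Z)-2-iodoprop-1-enyl]furan-2(5H)-one
Conditions: Grubbs II (5–8 mol %), CH2Cl2 (5 mM), 40 °C
Reagents that add atoms: none
Why: Ring-closing metathesis between the vinyl group and the acrylate (ethylene lost); the trisubstituted iodoalkene is inert to the Ru carbene.

## Union and endgame

From 18 onward the butenolide carbon is labelled R only because of a CIP priority change (I replaced by C); the spatial arrangement is unchanged.

**Step 15**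
Reactants: 7 and 17
Product: 18, (5R)-3-[(TBS-oxy)methyl]-5-[(1Z,6R)-5,6-dihydroxy-8,8-dimethoxy-2,6-dimethyloct-1-en-3-ynyl]furan-2(5H)-one (C5′ epimers)
Conditions: Pd(PPh3)4 (5 mol %), CuI (10 mol %), Et3N (2.5 equiv), degassed THF, 0 °C → rt, 1–2 h
Reagents that add atoms: none
Why: Sonogashira coupling forms C3–C4 with retention of the Z-alkene; low temperature and short time limit base-mediated epimerisation of the butenolide γ-H.

**Step 16**
Reactants: 18
Product: 19, the α′-hydroxy ynone: (5R)-3-[(TBS-oxy)methyl]-5-[(1Z,6R)-6-hydroxy-8,8-dimethoxy-2,6-dimethyl-5-oxooct-1-en-3-ynyl]furan-2(5H)-one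
Conditions: MnO2 (20 equiv), CH2Cl2, rt
Reagents that add atoms: none
Why: Chemoselective oxidation of the only secondary (propargylic) alcohol; this removes the stereo-random C1 centre.

**Step 17**
Reactants: 19
Product: 20, (5R)-3-[(TBS-oxy)methyl]-5-{(Z)-2-[(5R)-5-(2,2-dimethoxyethyl)-5-methyl-4-oxo-4,5-dihydrofuran-2-yl]prop-1-enyl}furan-2(5H)-one
Conditions: (p-CF3C6H4)3PAuCl (5 mol %), AgOTf (5 mol %), 4 Å MS, toluene, rt
Reagents that add atoms: none
Why: Au(I)-catalysed 5-endo-dig addition of the tertiary OH to the activated ynone gives the 3(2H)-furanone; C10 is not involved in bond breaking.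

**Step 18**
Reactants: 20
Product: 21, the 3-(hydroxymethyl)butenolide analogue of 20
Conditions: HF·pyridine, pyridine, THF, 0 °C
Reagents that add atoms: none
Why: Buffered, non-basic desilylation that spares the acetal and the base-labile butenolide.

**Step 19**
Reactants: 21
Product: 22, the 3-(bromomethyl)butenolide analogue of 20
Conditions: CBr4, PPh3, CH2Cl2, 0 °C
Reagents that add atoms: carbon tetrabromide, BrC(Br)(Br)Br
Why: Appel bromination of the primary allylic alcohol under neutral conditions.

**Step 20**
Reactants: 22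
Product: 23, bromo-aldehyde: {(2R)-5-[(Z)-1-((2R)-4-(bromomethyl)-5-oxo-2,5-dihydrofuran-2-yl)prop-1-en-2-yl]-2-methyl-3-oxo-2,3-dihydrofuran-2-yl}acetaldehyde (used crude)
Conditions: TsOH·H2O (cat.), acetone/H2O (10:1), rt
Reagents that add atoms: water, O
Why: Mild acetal hydrolysis; the electron-poor allylic bromide does not solvolyse, and the elimination-prone aldehyde is taken on immediately.

**Step 21**
Reactants: 23
Product: 24, (6R,7R,8S,10R)-8-hydroxy macrocycle (8-epi-desacyl-atripliciolide)
Conditions: CrCl2 (8 equiv), THF, rt, syringe-pump addition (final 2 mM)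
Reagents that add atoms: none
Why: Intramolecular Nozaki–Hiyama (Barbier-type) allylation: the allyl-Cr(III) attacks through C7 (SE2′) anti to the C6 side chain, giving the trans-fused α-methylene lactone (7R). The closed chair (Zimmerman–Traxler) transition state, with C9 anti to C11, gives the 7,8-anti alcohol (8S).

**Step 22**
Reactants: 24 and 25, tiglic acid
Product: 26, atripliciolide tiglate (6R,7R,8R,10R)
Conditions: PPh3, DIAD, toluene/THF, 0 °C → rt
Reagents that add atoms: tiglic acid (25), C/C=C(\C)C(=O)O
Why: Mitsunobu esterification proceeds by SN2 inversion at C8 (8S → 8R) and installs the E-configured tiglate without activating the acid carbonyl.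

## Compound list

1 | (S)-2-methylglycidol | C[C@]1(CO)CO1 | starting material
2 | (R)-2-methylpent-4-ene-1,2-diol | C[C@](O)(CO)CC=C | intermediate
3 | (R)-1-(TBDPS-oxy)-2-methylpent-4-en-2-ol | C[C@](O)(CO[Si](c1ccccc1)(c1ccccc1)C(C)(C)C)CC=C | intermediate
4 | (R)-1-(TBDPS-oxy)-4,4-dimethoxy-2-methylbutan-2-ol | C[C@](O)(CO[Si](c1ccccc1)(c1ccccc1)C(C)(C)C)CC(OC)OC | intermediate
5 | (R)-4,4-dimethoxy-2-methylbutane-1,2-diol | C[C@](O)(CO)CC(OC)OC | intermediate
6 | (R)-2-hydroxy-4,4-dimethoxy-2-methylbutanal | C[C@](O)(C=O)CC(OC)OC | intermediate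
7 | (3RS,4R)-6,6-dimethoxy-4-methylhex-1-yne-3,4-diol | C[C@](O)(C(O)C#C)CC(OC)OC | intermediate (fragment A)
8 | methyl 2-(hydroxymethyl)acrylate | C=C(CO)C(=O)OC | starting material
9 | methyl 2-[(TBS-oxy)methyl]acrylate | C=C(CO[Si](C)(C)C(C)(C)C)C(=O)OC | intermediate
10 | 2-[(TBS-oxy)methyl]acrylic acid | C=C(CO[Si](C)(C)C(C)(C)C)C(=O)O | intermediate
11 | but-2-yn-1-ol | CC#CCO | starting material
12 | (Z)-3-iodobut-2-en-1-ol | C/C(I)=C/CO | intermediate
13 | (Z)-3-iodobut-2-enal | C/C(I)=C/C=O | intermediate
14 | rac-(Z)-5-iodohexa-1,4-dien-3-ol | C/C(I)=C/C(O)C=C | intermediate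
15 | (S,Z)-5-iodohexa-1,4-dien-3-ol | C/C(I)=C/[C@@H](O)C=C | intermediate
16 | (S,Z)-5-iodohexa-1,4-dien-3-yl 2-[(TBS-oxy)methyl]acrylate | C/C(I)=C/[C@@H](OC(=O)C(=C)CO[Si](C)(C)C(C)(C)C)C=C | intermediate
17 | (5S)-3-[(TBS-oxy)methyl]-5-[(Z)-2-iodoprop-1-enyl]furan-2(5H)-one | C/C(I)=C/[C@@H]1C=C(CO[Si](C)(C)C(C)(C)C)C(=O)O1 | intermediate (fragment B)
18 | Sonogashira enyne diol | O=C1O[C@H](/C=C(/C)C#CC(O)[C@](C)(O)CC(OC)OC)C=C1CO[Si](C)(C)C(C)(C)C | intermediate
19 | α′-hydroxy ynone | O=C1O[C@H](/C=C(/C)C#CC(=O)[C@](C)(O)CC(OC)OC)C=C1CO[Si](C)(C)C(C)(C)C | intermediate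
20 | furanone–butenolide, OTBS, acetal | O=C1O[C@H](/C=C(/C)C2=CC(=O)[C@@](C)(CC(OC)OC)O2)C=C1CO[Si](C)(C)C(C)(C)C | intermediate
21 | furanone–butenolide, CH2OH, acetal | O=C1O[C@H](/C=C(/C)C2=CC(=O)[C@@](C)(CC(OC)OC)O2)C=C1CO | intermediate
22 | furanone–butenolide, CH2Br, acetal | O=C1O[C@H](/C=C(/C)C2=CC(=O)[C@@](C)(CC(OC)OC)O2)C=C1CBr | intermediate
23 | bromo-aldehyde | O=C1O[C@H](/C=C(/C)C2=CC(=O)[C@@](C)(CC=O)O2)C=C1CBr | intermediate
24 | (6R,7R,8S,10R)-8-hydroxy macrocycle (8-epi alcohol) | C=C1C(=O)O[C@@H]2/C=C(/C)C3=CC(=O)[C@@](C)(C[C@H](O)[C@@H]12)O3 | intermediate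
25 | tiglic acid | C/C=C(\C)C(=O)O | starting material
26 | atripliciolide tiglate | C=C1C(=O)O[C@@H]2/C=C(/C)C3=CC(=O)[C@@](C)(C[C@@H](OC(=O)/C(C)=C/C)[C@@H]12)O3 | target

## Totals and risks

Total step count: 22.
Longest linear sequence: 14 (steps 1–6 or 9–14, then 15–22).

Steps most likely to fail:

1. **Step 21 (Cr-mediated macrocyclisation).** The ring is strained, aldehyde 23 can β-eliminate to open the furanone, and the C8 outcome rests on a chair transition-state argument I could not model; the C8 configuration of 24 must be checked (J7,8 large for 8α-OH, about 2 Hz for 8β-OH).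
   - Fallback: reverse the ring order. Cyclise at the ynone stage with C10–OH silylated (aldehyde no longer elimination-prone, less rigid chain), then desilylate and form the furanone by transannular Au(I) cyclisation.
   - If the cyclisation instead gives the 8β-alcohol directly, replace step 22 by a retentive acylation (tiglic anhydride, DMAP).

2. **Step 22 (Mitsunobu on a hindered macrocyclic secondary alcohol).** Elimination and PPh3 addition to the methylene lactone can compete.
   - Fallback: abandon SN2 inversion. Oxidise 24 to the C8 ketone (DMP), reduce with a bulky hydride from the α-face to the 8β-alcohol, and acylate with tiglic anhydride/DMAP. If needed, mask the methylene lactone as its Me2NH adduct and release it with MeI/NaHCO3.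

3. **Step 15 (Sonogashira on the γ-alkenyl butenolide).** Amine base can epimerise C6, and Pd(0) can ionise the allylic lactone.
   - Fallback: couple ester 16 (no acidic C6–H) with 7 instead, and form the butenolide by RCM after the furanone is in place.
   - Alternatively, make the C3–C4 bond by base-free Stille coupling of the tributylstannyl alkyne from bis-silylated 7.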